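**Retrosynthetic overview**

1. Ring C (twelve-membered) is opened last at its CH(OAc)–CH2 bond: an (E)-enal on ring B and a 2-substituted allyl bromide on the ring A side chain, joined by a CrCl2 allylation.
2. The route rests on ring B, the cyclopentenone fused to ring A through the tetrasubstituted alkene. Its CH(OAc) carbon and the neighbouring CH (α to the ketone), which carries the (E)-trisubstituted alkenyl arm, form a cis homoallylic alcohol unit. That unit is cut back to a ring A-fused eight-membered diallylic ether by a [2,3]-Wittig ring contraction, which forms the bond between the ring A CH2–O carbon and the far alkene CH.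
3. The eight-membered ether comes from ring-closing metathesis of a vinyl carbinol (alkenyllithium plus acrolein) with the isopropenyl group of an (R)-carbinol attached by Williamson etherification.
4. Ring A comes from 2-methylcyclohex-2-en-1-one by asymmetric conjugate addition with enolate methylation, then Vilsmeier bromoformylation. Spectator groups are chosen to offer no competing acidic C–H to alkyllithium: an allylsilane (latent allyl bromide), a dimethyl acetal (latent enal) and a triethylsilyl ether (latent ketone).
5. Order of ring formation: ring A (present from step 1), the eight-membered ether, ring B, ring C.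

Key step: step 13

Assumption: the carbinol carbon made in step 10 later becomes the ring B ketone carbon; it is formed without control, both epimers are carried together from 21 to 27 (they converge at 28), and the SMILES of 21–27 leave this centre undefined.

**Route**

Step 1
Reactants: 1 2-methylcyclohex-2-en-1-one; 2 but-3-en-1-ylmagnesium bromide
Product: 4 (S)-3-(but-3-en-1-yl)-2,2-dimethylcyclohexan-1-one, via magnesium enolate 3 (not isolated)
Conditions: Cu(OTf)2 (cat.), chiral imidazolinium salt (NHC precursor, cat.), Et2O, −30 °C; then MeI, DMPU, 0 °C → rt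
Reagents that add atoms: iodomethane, CI
Why: Copper-catalysed asymmetric conjugate addition of a Grignard reagent to the α-substituted enone sets the ring A stereocentre under ligand control (ligand antipode chosen for S), and the regiodefined magnesium enolate is C-methylated at the carbon that becomes the gem-dimethyl centre (conjugate addition–enolate alkylation).

Step 2
Reactants: 4 (S)-3-(but-3-en-1-yl)-2,2-dimethylcyclohexan-1-one
Product: 6 methyl 3-[(1S)-2,2-dimethyl-3-oxocyclohexyl]propanoate, via methoxy hydroperoxide 5 (not isolated)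
Conditions: O3, NaOH, MeOH/CH2Cl2, −78 °C
Reagents that add atoms: ozone, [O-][O+]=O; methanol, CO
Why: Ozonolysis in basic methanol turns the terminal alkene directly into the methyl ester (the carbonyl oxide is trapped by methanol and the α-methoxy hydroperoxide loses water), leaves the hindered ketone alone and gives a side chain that survives the acidic next step.

Step 3
Reactants: 6 methyl 3-[(1S)-2,2-dimethyl-3-oxocyclohexyl]propanoate
Product: 8 methyl 3-[(1S)-3-bromo-4-formyl-2,2-dimethylcyclohex-3-en-1-yl]propanoate, via bromovinyl iminium bromide 7 (not isolated)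
Conditions: PBr3, DMF, CHCl3, 0 → 60 °C; aq. NaHCO3
Reagents that add atoms: phosphorus tribromide, BrP(Br)Br; N,N-dimethylformamide, CN(C)C=O; water, O
Why: Vilsmeier–Haack bromoformylation; the ketone can enolise only toward its CH2 side, so the formyl group enters there and bromide replaces the oxygen, which places the bromine next to the gem-dimethyl carbon.

Step 4
Reactants: 8 methyl 3-[(1S)-3-bromo-4-formyl-2,2-dimethylcyclohex-3-en-1-yl]propanoate
Product: 9 methyl 3-[(1S)-3-bromo-4-(hydroxymethyl)-2,2-dimethylcyclohex-3-en-1-yl]propanoate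
Conditions: NaBH4, MeOH, 0 °C
Reagents that add atoms: none
Why: Borohydride reduces the conjugated aldehyde in the 1,2 sense and leaves the methyl ester and the vinyl bromide.

Step 5
Reactants: 9 methyl 3-[(1S)-3-bromo-4-(hydroxymethyl)-2,2-dimethylcyclohex-3-en-1-yl]propanoate
Product: 11 [(4R)-2-bromo-3,3-dimethyl-4-{3-[(trimethylsilyl)methyl]but-3-en-1-yl}cyclohex-1-en-1-yl]methanol, via bis(silylmethyl) carbinol 10 (not isolated)
Conditions: Me3SiCH2MgCl (excess), CeCl3, THF, −78 °C → rt; then SiO2, CH2Cl2
Reagents that add atoms: (trimethylsilyl)methylmagnesium chloride, C[Si](C)(C)C[Mg]Cl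
Why: Double addition of the cerium-modified silylmethyl Grignard reagent to the ester and Peterson elimination of one silanol give the 2-substituted allylsilane, a base-stable latent allyl bromide; the free hydroxyl only consumes one equivalent of reagent.

Step 6
Reactants: 11 [(4R)-2-bromo-3,3-dimethyl-4-{3-[(trimethylsilyl)methyl]but-3-en-1-yl}cyclohex-1-en-1-yl]methanol
Product: 12 (4R)-2-bromo-1-(bromomethyl)-3,3-dimethyl-4-{3-[(trimethylsilyl)methyl]but-3-en-1-yl}cyclohex-1-ene
Conditions: CBr4, PPh3, CH2Cl2, 0 °C
Reagents that add atoms: carbon tetrabromide, BrC(Br)(Br)Br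
Why: Appel bromination of the primary allylic alcohol under neutral conditions, which the allylsilane and the vinyl bromide tolerate.

Step 7
Reactants: 13 isopropenylmagnesium bromide; 14 2,2-dimethoxyacetaldehyde (dried solution)
Product: 15 rac-1,1-dimethoxy-3-methylbut-3-en-2-ol
Conditions: THF, −78 → 0 °C; aq. NH4Cl
Reagents that add atoms: none
Why: 1,2-Addition of the alkenyl Grignard reagent to the aldehyde gives the racemic secondary allylic alcohol.

Step 8
Reactants: 15 rac-1,1-dimethoxy-3-methylbut-3-en-2-ol
Product: 16 (R)-1,1-dimethoxy-3-methylbut-3-en-2-ol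
Conditions: Ti(OiPr)4, D-(−)-diisopropyl tartrate, t-BuOOH (0.6 equiv), 4 Å MS, CH2Cl2, −20 °C
Reagents that add atoms: none
Why: Sharpless kinetic resolution; with D-(−)-tartrate the (S)-alcohol should be epoxidised fast, and the (R)-alcohol, which has the configuration needed at the ether carbon, is recovered.

Step 9
Reactants: 12 (4R)-2-bromo-1-(bromomethyl)-3,3-dimethyl-4-{3-[(trimethylsilyl)methyl]but-3-en-1-yl}cyclohex-1-ene; 16 (R)-1,1-dimethoxy-3-methylbut-3-en-2-ol
Product: 18 (4R)-2-bromo-1-({[(2R)-1,1-dimethoxy-3-methylbut-3-en-2-yl]oxy}methyl)-3,3-dimethyl-4-{3-[(trimethylsilyl)methyl]but-3-en-1-yl}cyclohex-1-ene, via sodium alkoxide 17 (not isolated)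
Conditions: 16, NaH, THF/DMF, 0 °C; then 12, Bu4NI (cat.), 0 °C → rt
Reagents that add atoms: none
Why: Williamson ether synthesis; the alkoxide displaces the primary allylic bromide by SN2, the vinyl bromide is inert, and the stereocentre of 16 is not touched.

Step 10
Reactants: 18 bromo ether; 19 acrolein
Product: 21 divinyl carbinol (the bromine of 18 replaced by a 1-hydroxyprop-2-en-1-yl group; both epimers at the new carbinol carbon), via vinyllithium 20 (not isolated)
Conditions: t-BuLi (2.1 equiv), THF, −78 °C; then acrolein, −78 °C; aq. NH4Cl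
Reagents that add atoms: none
Why: Bromine–lithium exchange is faster than any deprotonation at −78 °C and the hindered alkenyllithium adds 1,2 to acrolein; the new carbinol carbon is formed without control, which is harmless because it ends as the ketone carbon.

Step 11
Reactants: 21 divinyl carbinol
Product: 22 ring A-fused eight-membered diallylic ether with free hydroxyl (Z ring alkene; (R) ether carbon bearing CH(OMe)2; both epimers at the carbinol carbon)
Conditions: second-generation Grubbs catalyst (10 mol%), CH2Cl2 (0.002 M), 40 °C
Reagents that add atoms: none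
Why: Ring-closing metathesis starts at the vinyl carbinol and closes onto the isopropenyl group; the tetrasubstituted ring A alkene holds the two chains cis, only the Z alkene fits the eight-membered ring, and closure onto the allylsilane alkene would need a bridgehead alkene.

Step 12
Reactants: 22 eight-membered ether alcohol
Product: 23 triethylsilyl ether of 22 (precursor of the key step)
Conditions: Et3SiOTf, 2,6-lutidine, CH2Cl2, −78 °C
Reagents that add atoms: triethylsilyl trifluoromethanesulfonate, CC[Si](CC)(CC)OS(=O)(=O)C(F)(F)F
Why: Silyl triflate silylation of the hindered allylic alcohol; the triethylsilyl ether survives alkyllithium at low temperature and comes off later in mild acid.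

Step 13
Reactants: 23 silylated eight-membered diallylic ether
Product: 25 ring A/B cyclopentenol (hydroxyl and the (E)-4,4-dimethoxybut-2-en-2-yl group cis on ring B; silyloxy carbon both epimers), via lithiated ether 24 (not isolated)
Conditions: s-BuLi (1.5 equiv), THF, −78 → −40 °C; aq. NH4Cl
Reagents that add atoms: none
Why: Proposed new method: s-BuLi removes a hydrogen from the ring A CH2–O carbon of 23, the only α-oxygenated allylic CH2 in the molecule, and the α-alkoxy carbanion 24 attacks the ring alkene CH (the one bonded to the silyloxy carbon) suprafacially while the allylic C–O bond at the ether stereocentre breaks, a [2,3]-sigmatropic (Wittig) shift through a five-membered envelope transition state whose closest known relatives are the [2,3]-Wittig ring contractions of 13- and 17-membered diallylic or allylic propargylic ethers to 10- and 14-membered carbocyclic homoallylic alcohols. Ring B closes as the second five-membered ring of a cis-fused bicyclic transition state; seen from the ring A alkene this is a 5-(enolendo)-exo-trig-type closure, so the carbanion has to react through a lobe near the plane of that alkene, which is the orientation the eight-membered ring already gives to the C–H bonds of this CH2 group. The configuration at the new CH(alkenyl) carbon is set by the (R) ether carbon: the C–C bond forms on the alkene face that carries the departing oxygen, and the CH(OMe)2 group lies outside with H inside (avoiding A(1,3) strain with the ring carbon that is Z to it), which fixes both that face and the E geometry of the new trisubstituted alkene. The new carbinol centre is set by the bicyclic transition state itself, because the bridging oxygen and the migrating alkenyl carbon sit on the same face of the forming cyclopentene, so hydroxyl and alkenyl emerge cis. The step needs site-selective lithiation and must outrun 1,4-elimination of triethylsilanolate and the [1,2]-shift: the ether CH is tertiary, its C–H and the C–H and C–O bonds at the silyloxy carbon lie close to the nodal planes of the neighbouring π systems because the ring bonds take the perpendicular positions, and the allylsilane and the acetal offer no α-oxygenated allylic or benzylic hydrogen.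

Step 14
Reactants: 25 ring A/B cyclopentenol
Product: 26 ring B acetate of 25
Conditions: Ac2O, Et3N, DMAP (cat.), CH2Cl2, 0 °C → rt
Reagents that add atoms: acetic anhydride, CC(=O)OC(C)=O
Why: DMAP-catalysed acylation of the only free hydroxyl fixes the ring B acetate with retention.

Step 15
Reactants: 26 acetate
Product: 27 hydroxy (E)-enal (ring B carbinol free, both epimers; acetate and allylsilane intact)
Conditions: AcOH/THF/H2O (3:1:1), rt
Reagents that add atoms: water, O
Why: Mild aqueous acid cleaves the triethylsilyl ether and hydrolyses the allylic dimethyl acetal to the (E)-enal in one operation, while the acetate and the allylsilane are stable to acetic acid.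

Step 16
Reactants: 27 hydroxy enal
Product: 28 ring B enone bearing the (E)-enal arm and the allylsilane side chain
Conditions: Dess–Martin periodinane, NaHCO3, CH2Cl2, 0 °C → rt
Reagents that add atoms: none
Why: Dess–Martin oxidation of the secondary allylic alcohol under buffered conditions gives the ring B enone; both epimers converge here and the α-stereocentre is not exposed to base.

Step 17
Reactants: 28 keto enal allylsilane
Product: 29 keto enal allyl bromide
Conditions: NBS, propylene oxide, CH2Cl2, −78 °C
Reagents that add atoms: N-bromosuccinimide, O=C1CCC(=O)N1Br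
Why: Electrophilic bromodesilylation (SE2′) of the allylsilane, by far the most nucleophilic alkene present, gives the 2-substituted allyl bromide.

Step 18
Reactants: 29 keto enal allyl bromide
Product: 31 tricyclic alcohol with twelve-membered ring C, via allylchromium dichloride 30 (not isolated)
Conditions: CrCl2 (6 equiv), THF, rt, slow addition (final 0.002 M); aq. work-up
Reagents that add atoms: none
Why: Nozaki–Hiyama allylation; the allylchromium species (trivalent chromium) adds through its γ-carbon to the aldehyde in preference to the hindered ketone and closes ring C at high dilution, and the new carbinol configuration is expected from attack on the outer face of the enal in the macrocyclic transition state, the least secure stereocentre of the route.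

Step 19
Reactants: 31 tricyclic alcohol
Product: 32 CNP0121312.1 (target diacetate)
Conditions: Ac2O, pyridine, DMAP (cat.), CH2Cl2, 0 °C
Reagents that add atoms: acetic anhydride, CC(=O)OC(C)=O
Why: Acetylation of the secondary alcohol with retention gives the target.

**Compound list**

1 | 2-methylcyclohex-2-en-1-one | CC1=CCCCC1=O | starting material
2 | but-3-en-1-ylmagnesium bromide | C=CCC[Mg]Br | starting material
3 | bromomagnesium enolate from the conjugate addition (ring stereocentre as in 4) | C=CCC[C@@H]1CCCC(O[Mg]Br)=C1C | intermediate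
4 | (S)-3-(but-3-en-1-yl)-2,2-dimethylcyclohexan-1-one | C=CCC[C@@H]1CCCC(=O)C1(C)C | intermediate
5 | (S)-3-(3-hydroperoxy-3-methoxypropyl)-2,2-dimethylcyclohexan-1-one (both epimers at the peroxy carbon) | COC(OO)CC[C@@H]1CCCC(=O)C1(C)C | intermediate
6 | methyl 3-[(1S)-2,2-dimethyl-3-oxocyclohexyl]propanoate | COC(=O)CC[C@@H]1CCCC(=O)C1(C)C | intermediate
7 | bromovinyl iminium bromide (Vilsmeier adduct of 6) | COC(=O)CC[C@@H]1CCC(C=[N+](C)C)=C(Br)C1(C)C.[Br-] | intermediate
8 | methyl 3-[(1S)-3-bromo-4-formyl-2,2-dimethylcyclohex-3-en-1-yl]propanoate | COC(=O)CC[C@@H]1CCC(C=O)=C(Br)C1(C)C | intermediate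
9 | methyl 3-[(1S)-3-bromo-4-(hydroxymethyl)-2,2-dimethylcyclohex-3-en-1-yl]propanoate | COC(=O)CC[C@@H]1CCC(CO)=C(Br)C1(C)C | intermediate
10 | tertiary bis(trimethylsilylmethyl) carbinol from 9 | C[Si](C)(C)CC(O)(C[Si](C)(C)C)CC[C@@H]1CCC(CO)=C(Br)C1(C)C | intermediate
11 | [(4R)-2-bromo-3,3-dimethyl-4-{3-[(trimethylsilyl)methyl]but-3-en-1-yl}cyclohex-1-en-1-yl]methanol | C=C(C[Si](C)(C)C)CC[C@@H]1CCC(CO)=C(Br)C1(C)C | intermediate
12 | (4R)-2-bromo-1-(bromomethyl)-3,3-dimethyl-4-{3-[(trimethylsilyl)methyl]but-3-en-1-yl}cyclohex-1-ene | C=C(C[Si](C)(C)C)CC[C@@H]1CCC(CBr)=C(Br)C1(C)C | intermediate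
13 | isopropenylmagnesium bromide | C=C(C)[Mg]Br | starting material
14 | 2,2-dimethoxyacetaldehyde | COC(OC)C=O | starting material
15 | rac-1,1-dimethoxy-3-methylbut-3-en-2-ol | C=C(C)C(O)C(OC)OC | intermediate
16 | (R)-1,1-dimethoxy-3-methylbut-3-en-2-ol | C=C(C)[C@@H](O)C(OC)OC | intermediate
17 | sodium (R)-1,1-dimethoxy-3-methylbut-3-en-2-olate | C=C(C)[C@@H]([O-])C(OC)OC.[Na+] | intermediate
18 | (4R)-2-bromo-1-({[(2R)-1,1-dimethoxy-3-methylbut-3-en-2-yl]oxy}methyl)-3,3-dimethyl-4-{3-[(trimethylsilyl)methyl]but-3-en-1-yl}cyclohex-1-ene | C=C(C[Si](C)(C)C)CC[C@@H]1CCC(CO[C@H](C(C)=C)C(OC)OC)=C(Br)C1(C)C | intermediate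
19 | acrolein | C=CC=O | starting material
20 | alkenyllithium from 18 (lithium in place of the ring bromine) | C=C(C[Si](C)(C)C)CC[C@@H]1CCC(CO[C@H](C(C)=C)C(OC)OC)=C([Li])C1(C)C | intermediate
21 | divinyl carbinol: 18 with the ring bromine replaced by 1-hydroxyprop-2-en-1-yl (both epimers at the carbinol carbon) | C=C(C[Si](C)(C)C)CC[C@@H]1CCC(CO[C@H](C(C)=C)C(OC)OC)=C(C(O)C=C)C1(C)C | intermediate
22 | ring A-fused eight-membered diallylic ether, free hydroxyl (Z ring alkene, (R) ether carbon with CH(OMe)2, both epimers at the carbinol carbon) | C=C(C[Si](C)(C)C)CC[C@@H]1CCC2=C(C(O)/C=C(C)\[C@H](C(OC)OC)OC2)C1(C)C | intermediate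
23 | triethylsilyl ether of 22 | C=C(C[Si](C)(C)C)CC[C@@H]1CCC2=C(C(O[Si](CC)(CC)CC)/C=C(C)\[C@H](C(OC)OC)OC2)C1(C)C | intermediate
24 | 23 lithiated at the ring A CH2–O carbon | C=C(C[Si](C)(C)C)CC[C@@H]1CCC2=C(C(O[Si](CC)(CC)CC)/C=C(C)\[C@H](C(OC)OC)OC2[Li])C1(C)C | intermediate
25 | ring A/B cyclopentenol: hydroxyl cis to the (E)-4,4-dimethoxybut-2-en-2-yl group, triethylsilyloxy carbon both epimers | C=C(C[Si](C)(C)C)CC[C@@H]1CCC2=C(C(O[Si](CC)(CC)CC)[C@@H](/C(C)=C/C(OC)OC)[C@H]2O)C1(C)C | intermediate
26 | acetate of 25 | C=C(C[Si](C)(C)C)CC[C@@H]1CCC2=C(C(O[Si](CC)(CC)CC)[C@@H](/C(C)=C/C(OC)OC)[C@H]2OC(C)=O)C1(C)C | intermediate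
27 | hydroxy (E)-enal: ring B acetate, free ring B carbinol (both epimers), allylsilane side chain | C=C(C[Si](C)(C)C)CC[C@@H]1CCC2=C(C(O)[C@@H](/C(C)=C/C=O)[C@H]2OC(C)=O)C1(C)C | intermediate
28 | ring B enone with cis acetoxy and (E)-enal arm, allylsilane side chain | C=C(C[Si](C)(C)C)CC[C@@H]1CCC2=C(C(=O)[C@@H](/C(C)=C/C=O)[C@H]2OC(C)=O)C1(C)C | intermediate
29 | 28 with the allylsilane converted into the 2-(bromomethyl)allyl group | C=C(CBr)CC[C@@H]1CCC2=C(C(=O)[C@@H](/C(C)=C/C=O)[C@H]2OC(C)=O)C1(C)C | intermediate
30 | allylchromium dichloride from 29 | C=C(C[Cr](Cl)Cl)CC[C@@H]1CCC2=C(C(=O)[C@@H](/C(C)=C/C=O)[C@H]2OC(C)=O)C1(C)C | intermediate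
31 | tricyclic alcohol (target with free ring C hydroxyl) | C=C1CC[C@@H]2CCC3=C(C(=O)[C@@H](/C(C)=C/[C@@H](O)C1)[C@H]3OC(C)=O)C2(C)C | intermediate
32 | CNP0121312.1 | C=C1CC[C@@H]2CCC3=C(C(=O)[C@@H](/C(C)=C/[C@@H](OC(C)=O)C1)[C@H]3OC(C)=O)C2(C)C | target

**Step count and risks**

Total steps: 19. Longest linear sequence: 17 (steps 1–6 and 9–19).

Most likely to fail:

1. Step 13 (labelled). The carbanion has to turn out of conjugation with the ring A alkene to reach the ring alkene carbon, so three processes may take over: lithiation at another C–H, loss of triethylsilanolate by 1,4-elimination, or a [1,2]-shift. Fallback with known reactions only, setting out from 11 and returning at 27. MnO2 oxidises 11 to the bromo enal F1. An auxiliary-controlled, magnesium-halide-catalysed anti-aldol addition (MgBr2·OEt2 cat., Et3N, Me3SiCl; then dilute acid) of the separately prepared acyl thiazolidinethione F2 (auxiliary antipode chosen for the required sense) to F1 gives the anti β-hydroxy imide F3, which already holds both ring B stereocentres. Acetylation gives the acetate F4, and i-Bu2AlH at −78 °C reduces the activated imide to the aldehyde F5. An intramolecular Nozaki–Hiyama–Kishi reaction of the vinyl bromide with this aldehyde (CrCl2, NiCl2 cat., DMF) closes ring B at the bond between the ring A alkene carbon and the future ketone carbon and gives the cyclopentenol acetal F6. Aqueous acetic acid then hydrolyses the acetal of F6 to 27.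

2. Step 11. Ring closure onto the hindered isopropenyl group of the ether may be slow, so that dimerisation at the vinyl carbinol and alkene isomerisation win. Fallback, setting out from 12 and returning at 22: the eight-membered ring is closed at the bond between the ring A alkene carbon and the carbinol carbon instead. Commercial (Z)-3-iodobut-2-en-1-ol is silylated (TBSCl, imidazole) to the iodo silyl ether F7. Iodine–lithium exchange (t-BuLi) and addition to 14 give the racemic (Z)-carbinol F8, which is resolved by chromatography on a chiral phase to the (R,Z)-carbinol F9. Williamson etherification of F9 with 12 (NaH) gives the ether F10, PPTS in methanol frees the allylic alcohol F11, and MnO2 gives the (Z)-enal F12. CrCl2 with catalytic NiCl2 in DMF at high dilution then couples the vinyl bromide with the aldehyde (Nozaki–Hiyama–Kishi) and gives 22 with the Z ring alkene already in place.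

3. Step 18. Facial selectivity of the allylchromium addition to the enal inside the forming twelve-membered ring may be poor or opposite. Fallback, setting out from 29 and returning at 32: if the cyclisation gives mainly the epimeric alcohol F13, Mitsunobu esterification with acetic acid (PPh3, DIAD, AcOH) inverts that carbinol carbon and installs the acetate in one operation, in place of the retentive acetylation of step 19.

Further compounds
F1 | step 13 | (4R)-2-bromo-3,3-dimethyl-4-{3-[(trimethylsilyl)methyl]but-3-en-1-yl}cyclohex-1-ene-1-carbaldehyde | C=C(C[Si](C)(C)C)CC[C@@H]1CCC(C=O)=C(Br)C1(C)C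
F2 | step 13 | (E)-1-[(4S)-4-benzyl-2-thioxothiazolidin-3-yl]-5,5-dimethoxy-3-methylpent-3-en-1-one | COC(OC)/C=C(\C)CC(=O)N1C(=S)SC[C@@H]1Cc1ccccc1
F3 | step 13 | anti-aldol adduct of F1 and F2 (β-hydroxy imide with both ring B stereocentres) | C=C(C[Si](C)(C)C)CC[C@@H]1CCC([C@H](O)[C@H](/C(C)=C/C(OC)OC)C(=O)N2C(=S)SC[C@@H]2Cc2ccccc2)=C(Br)C1(C)C
F4 | step 13 | acetate of F3 | C=C(C[Si](C)(C)C)CC[C@@H]1CCC([C@H](OC(C)=O)[C@H](/C(C)=C/C(OC)OC)C(=O)N2C(=S)SC[C@@H]2Cc2ccccc2)=C(Br)C1(C)C
F5 | step 13 | β-acetoxy aldehyde from F4 | C=C(C[Si](C)(C)C)CC[C@@H]1CCC([C@H](OC(C)=O)[C@H](/C(C)=C/C(OC)OC)C=O)=C(Br)C1(C)C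
F6 | step 13 | ring A/B cyclopentenol acetate with dimethyl acetal (both epimers at the new carbinol carbon) | C=C(C[Si](C)(C)C)CC[C@@H]1CCC2=C(C(O)[C@@H](/C(C)=C/C(OC)OC)[C@H]2OC(C)=O)C1(C)C
F7 | step 11 | (Z)-tert-butyl[(3-iodobut-2-en-1-yl)oxy]dimethylsilane | C/C(I)=C/CO[Si](C)(C)C(C)(C)C
F8 | step 11 | rac-(Z)-5-[(tert-butyldimethylsilyl)oxy]-1,1-dimethoxy-3-methylpent-3-en-2-ol | COC(OC)C(O)/C(C)=C\CO[Si](C)(C)C(C)(C)C
F9 | step 11 | (2R,3Z)-5-[(tert-butyldimethylsilyl)oxy]-1,1-dimethoxy-3-methylpent-3-en-2-ol | COC(OC)[C@H](O)/C(C)=C\CO[Si](C)(C)C(C)(C)C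
F10 | step 11 | ether of 12 with F9 | C=C(C[Si](C)(C)C)CC[C@@H]1CCC(CO[C@@H](C(OC)OC)/C(C)=C\CO[Si](C)(C)C(C)(C)C)=C(Br)C1(C)C
F11 | step 11 | (Z)-allylic alcohol from F10 | C=C(C[Si](C)(C)C)CC[C@@H]1CCC(CO[C@@H](C(OC)OC)/C(C)=C\CO)=C(Br)C1(C)C
F12 | step 11 | (Z)-enal from F11 | C=C(C[Si](C)(C)C)CC[C@@H]1CCC(CO[C@@H](C(OC)OC)/C(C)=C\C=O)=C(Br)C1(C)C
F13 | step 18 | epimer of 31 at the ring C carbinol carbon | C=C1CC[C@@H]2CCC3=C(C(=O)[C@@H](/C(C)=C/[C@H](O)C1)[C@H]3OC(C)=O)C2(C)C
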